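The route rests on one disconnection: the four contiguous carbons C6–C5–C5'–C6' of quinone rings A and B (each ring numbered C1=O, C2–OH, C3–Me, C4=O, C5 axis carbon, C6 chain carbon; ring A bears the 2-methoxyphenethyl chain) are the four carbons of a conjugated diyne. A twofold Diels–Alder/bridge-opening benzannulation of a 2-silyloxy-3-methoxy-4-methylfuran onto the two ynones of an unsymmetrical diynedione closes both rings as hydroquinone monosilyl ethers and sets every ring substituent, while the tetra-ortho-substituted C5–C5' axis is never made by a coupling. The precursor is ArCH2CO–C≡C–C≡C–COCH2Ph (Ar = 2-methoxyphenyl); its carbonyls become the inner CH2 groups of the chains.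

Key step: step 10

Remarks on the chemistry (one line each):
- The ring numbering above is used for all intermediates; primed locants belong to ring B, which carries the phenethyl chain.
- The C5–C5' axis of 17–22 has four ortho substituents and is stereogenic; the target is drawn without axial configuration, so these compounds are taken as racemates.
- The diynedione 9 has an eight-carbon chain (ArCH2–CO–C≡C–C≡C–CO–CH2Ph) and is named as an octa-3,5-diyne-2,7-dione; a seven-carbon name cannot hold two ketones and two triple bonds in this array.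
- In 17 each ketone faces a hydroxyl of the other ring across the axis (C6 carbonyl/C4'–OH and C6' carbonyl/C4–OH); these pairs can close six-membered lactols and would trap benzylic cations as cyclic ethers, so both hydroxyls are methylated (step 11) before the ketones are reduced.

Step 1
Reactants: 1 2-(2-methoxyphenyl)ethanol
Product: 2 2-(2-methoxyphenyl)acetaldehyde
Conditions: Dess–Martin periodinane, CH2Cl2, 0 °C to rt; used crude
Reagents that add atoms: none
Why: Dess–Martin oxidation of a primary alcohol stops at the aldehyde under neutral conditions, which suits an arylacetaldehyde that enolises and self-condenses easily.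

Step 2
Reactants: 2 2-(2-methoxyphenyl)acetaldehyde; 3 ethynylmagnesium bromide
Product: 4 1-(2-methoxyphenyl)but-3-yn-2-ol (racemic)
Conditions: HC≡CMgBr (0.5 M in THF, 1.3 equiv), THF, −78 to 0 °C; then cold 1 M HCl
Reagents that add atoms: none
Why: 1,2-Addition of an alkynyl Grignard reagent to an aldehyde at low temperature should outrun enolisation; the carbinol centre forms racemic and is erased in step 6.

Step 3
Reactants: 5 phenylacetaldehyde; 3 ethynylmagnesium bromide
Product: 6 1-phenylbut-3-yn-2-ol (racemic)
Conditions: HC≡CMgBr (0.5 M in THF, 1.3 equiv), THF, −78 to 0 °C; then cold 1 M HCl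
Reagents that add atoms: none
Why: The same Grignard 1,2-addition as in step 2, on a substrate for which this ethynylation is well established; the racemic carbinol centre is erased in step 6.

Step 4
Reactants: 6 1-phenylbut-3-yn-2-ol
Product: 7 4-bromo-1-phenylbut-3-yn-2-ol (racemic)
Conditions: NBS, AgNO3 (10 mol %), acetone, rt, dark
Reagents that add atoms: N-bromosuccinimide, O=C1CCC(=O)N1Br
Why: Silver-catalysed electrophilic bromination of a terminal alkyne (through the silver acetylide) is selective for the sp C–H and leaves the secondary alcohol untouched.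

Step 5
Reactants: 4 1-(2-methoxyphenyl)but-3-yn-2-ol; 7 4-bromo-1-phenylbut-3-yn-2-ol
Product: 8 1-(2-methoxyphenyl)-8-phenylocta-3,5-diyne-2,7-diol (mixture of diastereomers)
Conditions: CuCl (5 mol %), NH2OH·HCl, 30% aq n-BuNH2, Et2O, 0 °C
Reagents that add atoms: none
Why: Cadiot–Chodkiewicz coupling joins the copper acetylide of 4 to the bromoalkyne 7 to give only the unsymmetrical diyne, with NH2OH·HCl keeping copper monovalent so that oxidative homocoupling is suppressed; propargylic alcohols are the classical substrates, and both carbinol centres disappear in step 6.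

Step 6
Reactants: 8 1-(2-methoxyphenyl)-8-phenylocta-3,5-diyne-2,7-diol
Product: 9 1-(2-methoxyphenyl)-8-phenylocta-3,5-diyne-2,7-dione
Conditions: Dess–Martin periodinane (2.5 equiv), CH2Cl2, 0 °C to rt; short SiO2 plug, used at once
Reagents that add atoms: none
Why: Dess–Martin oxidation converts both propargylic carbinols into ynones without base, which protects the electrophilic bis-ynone and its acidic benzylic CH2 groups.

Step 7
Reactants: 10 diethyl 2-methyl-3-oxobutanedioate
Product: 12 3-hydroxy-4-methylfuran-2(5H)-one, via ethyl 3-methyl-4,5-dioxooxolane-3-carboxylate 11 (not isolated)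
Conditions: 37% aq CH2O, K2CO3 (cat.), H2O/EtOH, 0 °C to rt; then 6 M HCl, reflux
Reagents that add atoms: formaldehyde, C=O
Why: Aldol hydroxymethylation of the doubly activated methine, lactonisation onto the oxalyl ester and acid hydrolysis–decarboxylation is the classical entry to α-keto-γ-butyrolactones, which rest as the conjugated enol; the single acidic C–H rules out double hydroxymethylation.

Step 8
Reactants: 12 3-hydroxy-4-methylfuran-2(5H)-one
Product: 13 3-methoxy-4-methylfuran-2(5H)-one
Conditions: Me2SO4, K2CO3, acetone, reflux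
Reagents that add atoms: dimethyl sulfate, COS(=O)(=O)OC
Why: O-Alkylation of the acidic enol (a vinylogous acid) by a hard methylating agent under weak base should give the methyl enol ether without opening the lactone.

Step 9
Reactants: 13 3-methoxy-4-methylfuran-2(5H)-one
Product: 14 tert-butyl[(3-methoxy-4-methylfuran-2-yl)oxy]dimethylsilane
Conditions: TBSOTf, Et3N, CH2Cl2, 0 °C to rt; stored under argon
Reagents that add atoms: tert-butyldimethylsilyl trifluoromethanesulfonate, CC(C)(C)[Si](C)(C)OS(=O)(=O)C(F)(F)F
Why: Soft enolisation of a butenolide at C5 by a silyl triflate and an amine gives the aromatic 2-silyloxyfuran (vinylogous silyl ketene acetal formation), the standard preparation of such dienes.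

Step 10
Reactants: 9 1-(2-methoxyphenyl)-8-phenylocta-3,5-diyne-2,7-dione; 14 tert-butyl[(3-methoxy-4-methylfuran-2-yl)oxy]dimethylsilane (two molecules are incorporated)
Product: 17 1-{3,3'-bis[(tert-butyldimethylsilyl)oxy]-6,6'-dihydroxy-4,4'-dimethoxy-5,5'-dimethyl-2'-(phenylacetyl)[1,1'-biphenyl]-2-yl}-2-(2-methoxyphenyl)ethan-1-one, via ring A monoadduct 15 (not isolated), via ring B monoadduct 16 (not isolated)
Conditions: 14 (4 equiv), toluene, rt then 90 °C, argon; SiO2
Reagents that add atoms: none
Why: Each ynone of 9 should undergo a polarised, asynchronous [4+2] cycloaddition with the electron-rich furan in which the unsubstituted, most nucleophilic furan C5 bonds to the inner diyne carbon (β to the neighbouring carbonyl, future C5 or C5') and the silyloxy-bearing furan C2 bonds to the acyl-bearing carbon (future C6 or C6'), after which the oxygen bridge opens at the silyl ketal bridgehead and the other bridgehead loses its proton, so that the ring aromatises with O-silyl at C1 and free OH at C4. The closest known reaction type is the Diels–Alder/bridge-opening benzannulation of 2-silyloxy- and 2-alkoxyfurans with acetylenic esters and ketones, run here on both triple bonds of one diyne. Rings A and B are each closed by an intermolecular [4+2] cycloaddition (bonds C1–C6 and C4–C5, then C1'–C6' and C4'–C5'), the C5–C5' bond being present from the start. No stereocentre is created, and the tetra-ortho-substituted axis forms as a racemate. The step needs orientational selectivity in both additions: it rests on the match between the vinylogous silyl ketene acetal terminus (furan C5–H, also the less hindered end) and the conjugate position of each ynone, and in the second addition the aryl-bearing alkyne carbon is both the β-carbon and the one that meets the small end of the diene. Excess 14 covers loss of diene to the phenols formed, and heating drives the slower second addition.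

Step 11
Reactants: 17 bis(hydroquinone monosilyl ether) diketone
Product: 18 1-{3,3'-bis[(tert-butyldimethylsilyl)oxy]-4,4',6,6'-tetramethoxy-5,5'-dimethyl-2'-(phenylacetyl)[1,1'-biphenyl]-2-yl}-2-(2-methoxyphenyl)ethan-1-one
Conditions: MeI, K2CO3, acetone, 50 °C (sealed)
Reagents that add atoms: iodomethane, CI
Why: Williamson O-methylation of the two phenols (K2CO3 deprotonates only ArOH, and any lactol tautomer reopens through its phenoxide) caps the C4 and C4' hydroxyls that would otherwise capture the benzylic cations of step 13 as cyclic ethers.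

Step 12
Reactants: 18 bis(methyl ether) diketone
Product: 19 1-{3,3'-bis[(tert-butyldimethylsilyl)oxy]-2'-(1-hydroxy-2-phenylethyl)-4,4',6,6'-tetramethoxy-5,5'-dimethyl[1,1'-biphenyl]-2-yl}-2-(2-methoxyphenyl)ethan-1-ol (mixture of diastereomers)
Conditions: NaBH4, THF/MeOH, 0 to 40 °C
Reagents that add atoms: none
Why: Borohydride reduction of the two aryl ketones gives benzylic alcohols whose new centres form without control next to the racemic axis; all diastereomers converge in step 13, and a shift of silyl from the C1 oxygen to the neighbouring alkoxide would be harmless there.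

Step 13
Reactants: 19 bis(benzylic alcohol)
Product: 20 3,3'-bis[(tert-butyldimethylsilyl)oxy]-4,4',6,6'-tetramethoxy-2-[2-(2-methoxyphenyl)ethyl]-5,5'-dimethyl-2'-(2-phenylethyl)-1,1'-biphenyl
Conditions: Et3SiH (6 equiv), CF3CO2H, CH2Cl2, 0 °C to rt
Reagents that add atoms: none
Why: Ionic hydrogenation, in which CF3CO2H ionises each benzylic alcohol to a cation stabilised by the electron-rich ring and Et3SiH delivers hydride irreversibly; any stilbene formed by E1 loss is reprotonated and reduced to the same product, and the methyl ethers cannot close a stable ring onto the cation.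

Step 14
Reactants: 20 bis(arylethyl) biaryl
Product: 21 4,4'-dimethoxy-2-[2-(2-methoxyphenyl)ethyl]-5,5'-dimethyl-2'-(2-phenylethyl)[1,1'-bi(cyclohexa-1,4-diene)]-3,3',6,6'-tetrone
Conditions: (NH4)2Ce(NO3)6 (5 equiv), MeCN/H2O, 0 °C
Reagents that add atoms: water, O
Why: Oxidative dealkylation/desilylation of para-dioxygenated arenes by (NH4)2Ce(NO3)6 (electron transfer from the most electron-rich rings, attack of water, loss of methanol and silanol) should give both para-quinones while the mono-oxygenated anisole ring and the phenyl ring stay untouched.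

Step 15
Reactants: 21 bis(2-methoxyquinone)
Product: 22 4,4'-dihydroxy-2-[2-(2-methoxyphenyl)ethyl]-5,5'-dimethyl-2'-(2-phenylethyl)[1,1'-bi(cyclohexa-1,4-diene)]-3,3',6,6'-tetrone (target, CNP0202346.0)
Conditions: 1 M aq NaOH, MeOH, rt, argon; then 1 M HCl
Reagents that add atoms: sodium hydroxide, [Na+].[OH-]
Why: The C2 and C2' methoxy groups are vinylogous esters, so hydroxide should replace methoxide by addition–elimination (the classical conversion of 2-methoxy-1,4-quinones into 2-hydroxy-1,4-quinones), the fully substituted rings offer no site for conjugate addition, and the side-chain aryl methyl ether is inert.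

Compound list
1 | 2-(2-methoxyphenyl)ethanol | COc1ccccc1CCO | starting material
2 | 2-(2-methoxyphenyl)acetaldehyde | COc1ccccc1CC=O | intermediate
3 | ethynylmagnesium bromide | C#C[Mg]Br | starting material
4 | 1-(2-methoxyphenyl)but-3-yn-2-ol (racemic) | COc1ccccc1CC(O)C#C | intermediate
5 | phenylacetaldehyde | O=CCc1ccccc1 | starting material
6 | 1-phenylbut-3-yn-2-ol (racemic) | OC(Cc1ccccc1)C#C | intermediate
7 | 4-bromo-1-phenylbut-3-yn-2-ol (racemic) | OC(Cc1ccccc1)C#CBr | intermediate
8 | 1-(2-methoxyphenyl)-8-phenylocta-3,5-diyne-2,7-diol (mixture of diastereomers) | COc1ccccc1CC(O)C#CC#CC(O)Cc1ccccc1 | intermediate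
9 | 1-(2-methoxyphenyl)-8-phenylocta-3,5-diyne-2,7-dione | COc1ccccc1CC(=O)C#CC#CC(=O)Cc1ccccc1 | intermediate
10 | diethyl 2-methyl-3-oxobutanedioate | CCOC(=O)C(=O)C(C)C(=O)OCC | starting material
11 | ethyl 3-methyl-4,5-dioxooxolane-3-carboxylate (racemic) | CCOC(=O)C1(C)COC(=O)C1=O | intermediate (not isolated)
12 | 3-hydroxy-4-methylfuran-2(5H)-one | CC1=C(O)C(=O)OC1 | intermediate
13 | 3-methoxy-4-methylfuran-2(5H)-one | COC1=C(C)COC1=O | intermediate
14 | tert-butyl[(3-methoxy-4-methylfuran-2-yl)oxy]dimethylsilane | COc1c(C)coc1O[Si](C)(C)C(C)(C)C | intermediate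
15 | ring A monoadduct: 1-[6-[(tert-butyldimethylsilyl)oxy]-3-hydroxy-5-methoxy-4-methyl-2-(3-oxo-4-phenylbut-1-yn-1-yl)phenyl]-2-(2-methoxyphenyl)ethan-1-one | COc1ccccc1CC(=O)c1c(O[Si](C)(C)C(C)(C)C)c(OC)c(C)c(O)c1C#CC(=O)Cc1ccccc1 | intermediate (not isolated)
16 | ring B monoadduct: 1-[6-[(tert-butyldimethylsilyl)oxy]-3-hydroxy-5-methoxy-2-[4-(2-methoxyphenyl)-3-oxobut-1-yn-1-yl]-4-methylphenyl]-2-phenylethan-1-one | COc1ccccc1CC(=O)C#Cc1c(O)c(C)c(OC)c(O[Si](C)(C)C(C)(C)C)c1C(=O)Cc1ccccc1 | intermediate (not isolated)
17 | 1-{3,3'-bis[(tert-butyldimethylsilyl)oxy]-6,6'-dihydroxy-4,4'-dimethoxy-5,5'-dimethyl-2'-(phenylacetyl)[1,1'-biphenyl]-2-yl}-2-(2-methoxyphenyl)ethan-1-one (racemic axis; C1/C1' OTBS, C2/C2' OMe, C3/C3' Me, C4/C4' OH) | COc1ccccc1CC(=O)c1c(O[Si](C)(C)C(C)(C)C)c(OC)c(C)c(O)c1-c1c(O)c(C)c(OC)c(O[Si](C)(C)C(C)(C)C)c1C(=O)Cc1ccccc1 | intermediate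
18 | 1-{3,3'-bis[(tert-butyldimethylsilyl)oxy]-4,4',6,6'-tetramethoxy-5,5'-dimethyl-2'-(phenylacetyl)[1,1'-biphenyl]-2-yl}-2-(2-methoxyphenyl)ethan-1-one (racemic axis) | COc1ccccc1CC(=O)c1c(O[Si](C)(C)C(C)(C)C)c(OC)c(C)c(OC)c1-c1c(OC)c(C)c(OC)c(O[Si](C)(C)C(C)(C)C)c1C(=O)Cc1ccccc1 | intermediate
19 | 1-{3,3'-bis[(tert-butyldimethylsilyl)oxy]-2'-(1-hydroxy-2-phenylethyl)-4,4',6,6'-tetramethoxy-5,5'-dimethyl[1,1'-biphenyl]-2-yl}-2-(2-methoxyphenyl)ethan-1-ol (mixture of diastereomers) | COc1ccccc1CC(O)c1c(O[Si](C)(C)C(C)(C)C)c(OC)c(C)c(OC)c1-c1c(OC)c(C)c(OC)c(O[Si](C)(C)C(C)(C)C)c1C(O)Cc1ccccc1 | intermediate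
20 | 3,3'-bis[(tert-butyldimethylsilyl)oxy]-4,4',6,6'-tetramethoxy-2-[2-(2-methoxyphenyl)ethyl]-5,5'-dimethyl-2'-(2-phenylethyl)-1,1'-biphenyl (racemic axis) | COc1ccccc1CCc1c(O[Si](C)(C)C(C)(C)C)c(OC)c(C)c(OC)c1-c1c(OC)c(C)c(OC)c(O[Si](C)(C)C(C)(C)C)c1CCc1ccccc1 | intermediate
21 | 4,4'-dimethoxy-2-[2-(2-methoxyphenyl)ethyl]-5,5'-dimethyl-2'-(2-phenylethyl)[1,1'-bi(cyclohexa-1,4-diene)]-3,3',6,6'-tetrone (racemic axis) | COc1ccccc1CCC1=C(C2=C(CCc3ccccc3)C(=O)C(OC)=C(C)C2=O)C(=O)C(C)=C(OC)C1=O | intermediate
22 | 4,4'-dihydroxy-2-[2-(2-methoxyphenyl)ethyl]-5,5'-dimethyl-2'-(2-phenylethyl)[1,1'-bi(cyclohexa-1,4-diene)]-3,3',6,6'-tetrone (racemic axis) | COc1ccccc1CCC1=C(C2=C(CCc3ccccc3)C(=O)C(O)=C(C)C2=O)C(=O)C(C)=C(O)C1=O | target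

Total step count: 15. Longest linear sequence: 10 steps (steps 1, 2, 5, 6, 10, 11, 12, 13, 14, 15).

Steps most likely to fail

1. Step 10. Three things may go wrong. Orientational control may erode in the first cycloaddition, because in the diynedione each outer alkyne carbon is also the vinylogous acceptor position of the far carbonyl. The furan may add in a conjugate sense without ring closure. The reaction may stall after one ring, because the remaining aryl ynone is hindered and the new phenol consumes the diene. The fallback unmasks one ynone at a time and sets out from 4 and 7. Silylation of 4 (TBSCl, imidazole, DMF) should give tert-butyl{[1-(2-methoxyphenyl)but-3-yn-2-yl]oxy}dimethylsilane F1. Cadiot–Chodkiewicz coupling of this with 7 under the conditions of step 5 should give 7-[(tert-butyldimethylsilyl)oxy]-8-(2-methoxyphenyl)-1-phenylocta-3,5-diyn-2-ol F2. Dess–Martin oxidation should give 7-[(tert-butyldimethylsilyl)oxy]-8-(2-methoxyphenyl)-1-phenylocta-3,5-diyn-2-one F3, whose single activated triple bond has an outer carbon conjugated to no second acceptor. Cycloaddition with 14 (toluene, 60 °C) should give the ring B arylalkyne 1-[2-{3-[(tert-butyldimethylsilyl)oxy]-4-(2-methoxyphenyl)but-1-yn-1-yl}-6-[(tert-butyldimethylsilyl)oxy]-3-hydroxy-5-methoxy-4-methylphenyl]-2-phenylethan-1-one F4. PPTS in MeOH should remove the alkyl silyl ether while the aryl silyl ether stays, giving 1-[6-[(tert-butyldimethylsilyl)oxy]-3-hydroxy-2-[3-hydroxy-4-(2-methoxyphenyl)but-1-yn-1-yl]-5-methoxy-4-methylphenyl]-2-phenylethan-1-one F5. MnO2 in CH2Cl2 should then give the aryl ynone 16 as an isolated compound. Heating 16 with fresh 14 in a separate, second benzannulation brings the material back to the route at 17.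

2. Step 13. The benzylic cations may be intercepted by neighbouring oxygen functions (loss of a silyl group followed by ring closure onto the other ring), or ionisation at the crowded carbinols may be sluggish. The fallback leaves the cationic manifold and sets out from 19. Syn-elimination with the Burgess reagent (toluene, 70 °C) should give 3,3'-bis[(tert-butyldimethylsilyl)oxy]-4,4',6,6'-tetramethoxy-2-[(E)-2-(2-methoxyphenyl)ethenyl]-5,5'-dimethyl-2'-[(E)-2-phenylethenyl]-1,1'-biphenyl F6. Hydrogenation of its two 1,2-disubstituted alkenes (H2, Pd/C, EtOAc) should return to the route at 20.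

3. Step 6. The bis-ynone may degrade while the second carbinol is still being oxidised, through conjugate addition of acetate or water or through enolisation of the benzylic CH2 groups. The fallback sets the ketone level before the sp–sp bond is made and starts from 4 and 6. Separate Dess–Martin oxidations should give 1-(2-methoxyphenyl)but-3-yn-2-one F7 and 1-phenylbut-3-yn-2-one F8. Oxidative cross-coupling under Hay conditions (CuCl, TMEDA, O2, acetone, rt) should give 9 together with the two symmetrical diynediones. These differ from 9 by one methoxy group each and should be separable by chromatography; the cost is a statistical distribution. The route is rejoined at 9.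

Further compounds
F1 | step 10 | tert-butyl{[1-(2-methoxyphenyl)but-3-yn-2-yl]oxy}dimethylsilane | COc1ccccc1CC(C#C)O[Si](C)(C)C(C)(C)C
F2 | step 10 | 7-[(tert-butyldimethylsilyl)oxy]-8-(2-methoxyphenyl)-1-phenylocta-3,5-diyn-2-ol | COc1ccccc1CC(O[Si](C)(C)C(C)(C)C)C#CC#CC(O)Cc1ccccc1
F3 | step 10 | 7-[(tert-butyldimethylsilyl)oxy]-8-(2-methoxyphenyl)-1-phenylocta-3,5-diyn-2-one | COc1ccccc1CC(O[Si](C)(C)C(C)(C)C)C#CC#CC(=O)Cc1ccccc1
F4 | step 10 | 1-[2-{3-[(tert-butyldimethylsilyl)oxy]-4-(2-methoxyphenyl)but-1-yn-1-yl}-6-[(tert-butyldimethylsilyl)oxy]-3-hydroxy-5-methoxy-4-methylphenyl]-2-phenylethan-1-one | COc1ccccc1CC(O[Si](C)(C)C(C)(C)C)C#Cc1c(O)c(C)c(OC)c(O[Si](C)(C)C(C)(C)C)c1C(=O)Cc1ccccc1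
F5 | step 10 | 1-[6-[(tert-butyldimethylsilyl)oxy]-3-hydroxy-2-[3-hydroxy-4-(2-methoxyphenyl)but-1-yn-1-yl]-5-methoxy-4-methylphenyl]-2-phenylethan-1-one | COc1ccccc1CC(O)C#Cc1c(O)c(C)c(OC)c(O[Si](C)(C)C(C)(C)C)c1C(=O)Cc1ccccc1
F6 | step 13 | 3,3'-bis[(tert-butyldimethylsilyl)oxy]-4,4',6,6'-tetramethoxy-2-[(E)-2-(2-methoxyphenyl)ethenyl]-5,5'-dimethyl-2'-[(E)-2-phenylethenyl]-1,1'-biphenyl | COc1ccccc1/C=C/c1c(O[Si](C)(C)C(C)(C)C)c(OC)c(C)c(OC)c1-c1c(OC)c(C)c(OC)c(O[Si](C)(C)C(C)(C)C)c1/C=C/c1ccccc1
F7 | step 6 | 1-(2-methoxyphenyl)but-3-yn-2-one | COc1ccccc1CC(=O)C#C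
F8 | step 6 | 1-phenylbut-3-yn-2-one | O=C(Cc1ccccc1)C#C
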